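**Retrosynthetic overview**

- Feature: the only non-aromatic ring is the γ-lactone O1–C2(=O)–C3–C4–C5, and its C3 already carries oxygen. Without its two trans arylmethyl arms it is a 3-alkoxyfuran-2(5H)-one with a C3=C4 double bond.
- Last disconnection: the three O-benzyl groups (two phenolic, one on the C3 oxygen) lead back to a fully benzylated lactone.
- Key disconnection: C4–CH2Ar (syringyl arm) by copper-catalysed asymmetric 1,4-addition of a benzylic zinc chloride to 3-(benzyloxy)furan-2(5H)-one, then C3–CH2Ar (vanillyl arm) by benzylation of the C3 enolate so formed, in the same operation.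
- No ring is formed. The lactone comes from α-hydroxy-γ-butyrolactone (O-benzylation, α-selenenylation, selenoxide elimination); the two benzylic halides come from syringaldehyde and vanillin.

Key step: step 11

Assumption: racemic α-hydroxy-γ-butyrolactone is used, because its stereocentre becomes sp2 in step 3.
Assumption: the sense of induction of a copper–Josiphos catalyst on a 3-alkoxybutenolide is not known; the antipode written as (R,Sp) stands for whichever one directs the arylmethyl group to the Si face of C4 (giving 4S).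

**Route**

Step 1
Reactants: 1 α-hydroxy-γ-butyrolactone (racemic)
Product: 2 3-(benzyloxy)oxolan-2-one (racemic)
Conditions: BnOC(=NH)CCl3, TfOH (cat.), CH2Cl2/cyclohexane, 0 °C → rt
Reagents that add atoms: benzyl 2,2,2-trichloroacetimidate, N=C(OCc1ccccc1)C(Cl)(Cl)Cl
Why: Acid-catalysed O-benzylation with the trichloroacetimidate needs no base, so the lactone should be neither opened nor enolised.

Step 2
Reactants: 2 3-(benzyloxy)oxolan-2-one
Product: 3 3-(benzyloxy)-3-(phenylselanyl)oxolan-2-one (racemic)
Conditions: LDA, THF, −78 °C; PhSeBr, −78 °C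
Reagents that add atoms: phenylselenyl bromide, Br[Se]c1ccccc1
Why: The lithium enolate can form only at C3 and should be trapped there by the selenium electrophile (enolate α-selenenylation).

Step 3
Reactants: 3 3-(benzyloxy)-3-(phenylselanyl)oxolan-2-one
Product: 4 3-(benzyloxy)furan-2(5H)-one
Conditions: 30% H2O2, pyridine, CH2Cl2, 0 °C → rt
Reagents that add atoms: none
Why: Oxidation to the selenoxide is followed by syn-elimination (selenoxide elimination), which can take a hydrogen only from C4 and so should give the C3=C4 butenolide.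

Step 4
Reactants: 5 vanillin
Product: 6 4-(benzyloxy)-3-methoxybenzaldehyde
Conditions: BnBr, K2CO3, DMF, rt
Reagents that add atoms: benzyl bromide, BrCc1ccccc1
Why: Williamson ether synthesis on the phenoxide; the aldehyde is not affected.

Step 5
Reactants: 6 4-(benzyloxy)-3-methoxybenzaldehyde
Product: 7 [4-(benzyloxy)-3-methoxyphenyl]methanol
Conditions: NaBH4, MeOH, 0 °C
Reagents that add atoms: none
Why: Borohydride reduction of the aldehyde to the benzylic alcohol.

Step 6
Reactants: 7 [4-(benzyloxy)-3-methoxyphenyl]methanol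
Product: 8 1-(benzyloxy)-4-(bromomethyl)-2-methoxybenzene
Conditions: PBr3, CH2Cl2, 0 °C; used at once
Reagents that add atoms: phosphorus tribromide, BrP(Br)Br
Why: Bromination of the benzylic alcohol through its phosphite ester (SN2 by bromide); the benzyl aryl ether should survive the short, cold exposure.

Step 7
Reactants: 9 syringaldehyde
Product: 10 4-(benzyloxy)-3,5-dimethoxybenzaldehyde
Conditions: BnBr, K2CO3, DMF, 60 °C
Reagents that add atoms: benzyl bromide, BrCc1ccccc1
Why: Williamson ether synthesis; mild heating compensates for the two flanking methoxy groups.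

Step 8
Reactants: 10 4-(benzyloxy)-3,5-dimethoxybenzaldehyde
Product: 11 [4-(benzyloxy)-3,5-dimethoxyphenyl]methanol
Conditions: NaBH4, MeOH/THF, 0 °C
Reagents that add atoms: none
Why: Borohydride reduction of the aldehyde to the benzylic alcohol.

Step 9
Reactants: 11 [4-(benzyloxy)-3,5-dimethoxyphenyl]methanol
Product: 12 2-(benzyloxy)-5-(chloromethyl)-1,3-dimethoxybenzene
Conditions: SOCl2, CH2Cl2, 0 °C → rt
Reagents that add atoms: thionyl chloride, O=S(Cl)Cl
Why: Chlorination through the chlorosulfite; the chloride is chosen over the bromide because an electron-rich benzylic chloride should insert zinc with little Wurtz homocoupling.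

Step 10
Reactants: 12 2-(benzyloxy)-5-(chloromethyl)-1,3-dimethoxybenzene
Product: 13 [4-(benzyloxy)-3,5-dimethoxybenzyl]zinc chloride (LiCl complex, titrated THF solution)
Conditions: Zn dust (activated with BrCH2CH2Br and Me3SiCl), LiCl, THF, 25 °C
Reagents that add atoms: zinc, [Zn]
Why: LiCl-accelerated oxidative insertion of zinc into the benzylic C–Cl bond; the ethers are inert and the solution is used directly.

Step 11
Reactants: 4 3-(benzyloxy)furan-2(5H)-one; 13 [4-(benzyloxy)-3,5-dimethoxybenzyl]zinc chloride; 8 1-(benzyloxy)-4-(bromomethyl)-2-methoxybenzene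
Product: 16 (3S,4S)-3-(benzyloxy)-3-[4-(benzyloxy)-3-methoxybenzyl]-4-[4-(benzyloxy)-3,5-dimethoxybenzyl]oxolan-2-one, via silyl ketene acetal 14 (not isolated), via lithium enolate 15 (not isolated)
Conditions: CuBr·SMe2 (5 mol %), (R,Sp)-Josiphos (6 mol %), Me3SiCl (2 equiv), THF, −40 → −20 °C; evaporate, pentane, filter under Ar; MeLi (1.05 equiv), THF, −20 °C; then 8, DMPU, −78 → −20 °C
Reagents that add atoms: none
Why: Proposed new method: the benzylic zinc chloride transmetalates to the diphosphine-bound copper(I) centre, the chiral benzylcopper species π-complexes the C3=C4 bond and adds at C4 while Me3SiCl captures the lactone carbonyl oxygen, and reductive elimination releases silyl ketene acetal 14; after removal of the zinc salts, MeLi cleaves the O–Si bond to lithium enolate 15, which is C-benzylated by 8 in an SN2 reaction. The closest known reaction types are copper-catalysed asymmetric conjugate additions of organozinc and Grignard reagents to α,β-unsaturated lactones with trapping of the enolate, the stoichiometric copper/Me3SiCl-mediated 1,4-addition of benzylic zinc chlorides to enones, and the tandem conjugate addition–benzylation of butenolides; new here are the benzylic zinc halide under catalytic chiral copper and an acceptor that carries an ether oxygen on its α-carbon. No ring is closed, since the lactone is present from the start. C4 (S) is set by the catalyst, which must deliver the arylmethyl group to the Si face of C4, and C3 (S) is set by the substrate, because the bromide approaches the planar enolate on the face opposite the new C4 arylmethyl group, which leaves the two arylmethyl groups trans and the C3 oxygen cis to the C4 substituent. The step needs 1,4- and not 1,2-addition and C- and not O-alkylation: the first is secured because 13 does not attack the lactone without copper and the soft copper nucleophile prefers the alkene terminus, whose lowered electrophilicity (donation from the C3 ether oxygen) is offset by silyl activation and the strain of the butenolide, the second by the lithium counter-ion and the soft benzylic bromide.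

Step 12
Reactants: 16 (3S,4S)-3-(benzyloxy)-3-[4-(benzyloxy)-3-methoxybenzyl]-4-[4-(benzyloxy)-3,5-dimethoxybenzyl]oxolan-2-one
Product: 17 (3S,4S)-3-hydroxy-3-(4-hydroxy-3-methoxybenzyl)-4-(4-hydroxy-3,5-dimethoxybenzyl)oxolan-2-one
Conditions: H2 (1 atm), Pd(OH)2/C, EtOAc/EtOH, rt
Reagents that add atoms: none
Why: Catalytic hydrogenolysis should cleave all three O–CH2Ph bonds, the tertiary C3 ether included; no bond to C3 or C4 is broken, so both stereocentres are kept and the lactone and methyl ethers are untouched.

**Compound list**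

1 | α-hydroxy-γ-butyrolactone (3-hydroxyoxolan-2-one, racemic) | OC1CCOC1=O | starting material
2 | 3-(benzyloxy)oxolan-2-one (racemic) | O=C1OCCC1OCc1ccccc1 | intermediate
3 | 3-(benzyloxy)-3-(phenylselanyl)oxolan-2-one (racemic) | O=C1OCCC1(OCc1ccccc1)[Se]c1ccccc1 | intermediate
4 | 3-(benzyloxy)furan-2(5H)-one | O=C1OCC=C1OCc1ccccc1 | intermediate
5 | vanillin (4-hydroxy-3-methoxybenzaldehyde) | COc1cc(C=O)ccc1O | starting material
6 | 4-(benzyloxy)-3-methoxybenzaldehyde | COc1cc(C=O)ccc1OCc1ccccc1 | intermediate
7 | [4-(benzyloxy)-3-methoxyphenyl]methanol | COc1cc(CO)ccc1OCc1ccccc1 | intermediate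
8 | 1-(benzyloxy)-4-(bromomethyl)-2-methoxybenzene | COc1cc(CBr)ccc1OCc1ccccc1 | intermediate
9 | syringaldehyde (4-hydroxy-3,5-dimethoxybenzaldehyde) | COc1cc(C=O)cc(OC)c1O | starting material
10 | 4-(benzyloxy)-3,5-dimethoxybenzaldehyde | COc1cc(C=O)cc(OC)c1OCc1ccccc1 | intermediate
11 | [4-(benzyloxy)-3,5-dimethoxyphenyl]methanol | COc1cc(CO)cc(OC)c1OCc1ccccc1 | intermediate
12 | 2-(benzyloxy)-5-(chloromethyl)-1,3-dimethoxybenzene | COc1cc(CCl)cc(OC)c1OCc1ccccc1 | intermediate
13 | [4-(benzyloxy)-3,5-dimethoxybenzyl]zinc chloride (LiCl complex in THF) | COc1cc(C[Zn]Cl)cc(OC)c1OCc1ccccc1 | intermediate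
14 | {[(4S)-3-(benzyloxy)-4-[4-(benzyloxy)-3,5-dimethoxybenzyl]-4,5-dihydrofuran-2-yl]oxy}trimethylsilane | C[Si](C)(C)OC1=C(OCc2ccccc2)[C@@H](Cc2cc(OC)c(OCc3ccccc3)c(OC)c2)CO1 | intermediate
15 | lithium (4S)-3-(benzyloxy)-4-[4-(benzyloxy)-3,5-dimethoxybenzyl]-4,5-dihydrofuran-2-olate | [Li+].[O-]C1=C(OCc2ccccc2)[C@@H](Cc2cc(OC)c(OCc3ccccc3)c(OC)c2)CO1 | intermediate
16 | (3S,4S)-3-(benzyloxy)-3-[4-(benzyloxy)-3-methoxybenzyl]-4-[4-(benzyloxy)-3,5-dimethoxybenzyl]oxolan-2-one | COc1cc(C[C@@]2(OCc3ccccc3)C(=O)OC[C@@H]2Cc2cc(OC)c(OCc3ccccc3)c(OC)c2)ccc1OCc1ccccc1 | intermediate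
17 | (3S,4S)-3-hydroxy-3-(4-hydroxy-3-methoxybenzyl)-4-(4-hydroxy-3,5-dimethoxybenzyl)oxolan-2-one | COc1cc(C[C@@]2(O)C(=O)OC[C@@H]2Cc2cc(OC)c(O)c(OC)c2)ccc1O | target

**Step count and risks**

Total steps: 12. Longest linear sequence: 6 steps (9 → 10 → 11 → 12 → 13 → 16 → 17; steps 7–12).

1. Step 11 (proposed new method). What may go wrong:
   - the conjugate addition may be too slow, because the C3 ether oxygen donates into C4, so that the benzylcopper intermediate is lost by homocoupling;
   - facial discrimination at C4 may be poor;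
   - to a lesser extent, the silyl ketene acetal may hydrolyse during salt removal.

   Fallback (known chemistry, chiral pool): it sets out from alcohol 11 and bromide 8 and comes back to the route at lithium enolate 15. Alcohol 11 with PBr3 would give 2-(benzyloxy)-5-(bromomethyl)-1,3-dimethoxybenzene F1. The dianion of commercial diisopropyl (S)-malate (LiHMDS, THF, −78 → −15 °C) would be alkylated by F1 anti to the alkoxide (Fráter–Seebach alkylation) to give diisopropyl (2S,3R)-2-hydroxy-3-[4-(benzyloxy)-3,5-dimethoxybenzyl]butanedioate F2. Saponification (KOH, aqueous dioxane) would give (2S,3R)-2-hydroxy-3-[4-(benzyloxy)-3,5-dimethoxybenzyl]butanedioic acid F3. 2,2-Dimethoxypropane/TsOH would tie up the α-hydroxy acid as (2R)-3-[4-(benzyloxy)-3,5-dimethoxyphenyl]-2-[(4S)-2,2-dimethyl-5-oxo-1,3-dioxolan-4-yl]propanoic acid F4. BH3·SMe2 would reduce the free acid to (5S)-5-[(2S)-1-[4-(benzyloxy)-3,5-dimethoxyphenyl]-3-hydroxypropan-2-yl]-2,2-dimethyl-1,3-dioxolan-4-one F5. TsOH would then lactonise it, with loss of acetone, to (3S,4S)-4-[4-(benzyloxy)-3,5-dimethoxybenzyl]-3-hydroxyoxolan-2-one F6. O-Benzylation with benzyl trichloroacetimidate/TfOH would give (3S,4S)-3-(benzyloxy)-4-[4-(benzyloxy)-3,5-dimethoxybenzyl]oxolan-2-one F7. LDA (THF, −78 °C) would convert F7 into lithium enolate 15, which is benzylated with 8 as in the last stage of step 11 to reach 16.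

2. Step 3. What may go wrong: the benzeneselenenic acid released may add back to the electron-rich enol-ether double bond, or excess peroxide may degrade the product oxidatively. Fallback: it sets out from 1 and comes back at 4. Oxidation of 1 (Dess–Martin periodinane, CH2Cl2) would give the α-keto lactone, which should rest as its enol 3-hydroxyfuran-2(5H)-one F8; O-benzylation of this acidic enol (BnBr, K2CO3, acetone) would give 4. This is not the first choice because the keto lactone can self-condense by aldol reaction.

3. Step 12. What may go wrong: hydrogenolysis may stall at the hindered tertiary C3 benzyl ether after the two phenolic ethers have been cleaved, and forcing conditions may begin to saturate the electron-rich arenes. Fallback: it sets out from 16 and comes back at 17. Lewis-acid debenzylation (BCl3, pentamethylbenzene as cation scavenger, CH2Cl2, −78 °C) would replace hydrogenolysis; the aryl methyl ethers should survive at this temperature. No new compound is formed on the way.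

**Further compounds**

F1 | step 11 | 2-(benzyloxy)-5-(bromomethyl)-1,3-dimethoxybenzene | COc1cc(CBr)cc(OC)c1OCc1ccccc1
F2 | step 11 | diisopropyl (2S,3R)-2-hydroxy-3-[4-(benzyloxy)-3,5-dimethoxybenzyl]butanedioate | CC(C)OC(=O)[C@@H](O)[C@@H](Cc1cc(OC)c(OCc2ccccc2)c(OC)c1)C(=O)OC(C)C
F3 | step 11 | (2S,3R)-2-hydroxy-3-[4-(benzyloxy)-3,5-dimethoxybenzyl]butanedioic acid | OC(=O)[C@@H](O)[C@@H](Cc1cc(OC)c(OCc2ccccc2)c(OC)c1)C(=O)O
F4 | step 11 | (2R)-3-[4-(benzyloxy)-3,5-dimethoxyphenyl]-2-[(4S)-2,2-dimethyl-5-oxo-1,3-dioxolan-4-yl]propanoic acid | CC1(C)OC(=O)[C@@H](O1)[C@@H](Cc1cc(OC)c(OCc2ccccc2)c(OC)c1)C(=O)O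
F5 | step 11 | (5S)-5-[(2S)-1-[4-(benzyloxy)-3,5-dimethoxyphenyl]-3-hydroxypropan-2-yl]-2,2-dimethyl-1,3-dioxolan-4-one | CC1(C)OC(=O)[C@@H](O1)[C@@H](Cc1cc(OC)c(OCc2ccccc2)c(OC)c1)CO
F6 | step 11 | (3S,4S)-4-[4-(benzyloxy)-3,5-dimethoxybenzyl]-3-hydroxyoxolan-2-one | O=C1OC[C@H](Cc2cc(OC)c(OCc3ccccc3)c(OC)c2)[C@@H]1O
F7 | step 11 | (3S,4S)-3-(benzyloxy)-4-[4-(benzyloxy)-3,5-dimethoxybenzyl]oxolan-2-one | O=C1OC[C@H](Cc2cc(OC)c(OCc3ccccc3)c(OC)c2)[C@@H]1OCc1ccccc1
F8 | step 3 | 3-hydroxyfuran-2(5H)-one | OC1=CCOC1=O
F0 | step 12 | none | none
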